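**Retrosynthetic overview**

1. Ring numbering: C1 (quaternary; OH and C7H2OH), C2 (OBz), C3=C4, C5 (OBz), C6 (OH). The plan rests on the cis C1–OH/C6–OH pair next to the trans C2 benzoate on the one cyclohexene ring: C6–OH is the bromine-flanked carbinol of an arene cis-dihydrodiol, and C1–O/C2–O are the two C–O bonds of a C1–C2 vinyl oxirane.
2. C5–OBz ⇐ Mitsunobu inversion of the C5 carbinol; C2–OBz/C1–OH ⇐ anti opening of the oxirane by benzoic acid at allylic C2.
3. Oxirane ⇐ C6–OH-directed VO(acac)2/t-BuOOH epoxidation of the C1=C2 alkene of a 5-O-silyl dienol.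
4. C1–C7 ⇐ Stille hydroxymethylation of (1S,2S)-3-bromocyclohexa-3,5-diene-1,2-diol.
5. Ring order: the carbocycle is bought; the oxirane (step 4) is the only ring built and is opened in step 5; a temporary C1/C6 dioxolane (steps 6 to 10) only masks the diol.

Key step: step 4

Remark on the chemistry: α denotes the ring face that carries both hydroxyls of 1 (and the C6 hydroxyl throughout), β the opposite face; in 1 the bromine sits on C1 and the hydroxyls on C5 and C6 of the route numbering. Compound 1 is assumed to be the commercial dioxygenase-derived enantiomer.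

**Route**

Step 1
Reactants: 1 (1S,2S)-3-bromocyclohexa-3,5-diene-1,2-diol; 2 (tributylstannyl)methanol
Product: 3 (1S,2R)-3-(hydroxymethyl)cyclohexa-3,5-diene-1,2-diol (C7H2OH on C1; 5α,6α-diol)
Conditions: Pd(PPh3)4 (5 mol %), 1,4-dioxane, 80 °C, Ar, dark
Reagents that add atoms: (tributylstannyl)methanol (2), CCCC[Sn](CCCC)(CCCC)CO
Why: Stille coupling, in which the dienyl C–Br bond adds to zerovalent palladium, the α-oxygenated CH2OH group is transferred from tin in preference to butyl and reductive elimination forms C1–C7; neither carbinol stereocentre is touched, and free halo-arene cis-dihydrodiols are known to tolerate palladium cross-coupling.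

Step 2
Reactants: 3 triol
Product: 4 C1-[(tert-butyldiphenylsilyloxy)methyl]cyclohexa-1,3-diene-5α,6α-diol
Conditions: TBDPSCl (1.05 equiv), imidazole, DMF, 0 °C
Reagents that add atoms: tert-butyl(chloro)diphenylsilane, CC(C)(C)[Si](Cl)(c1ccccc1)c1ccccc1
Why: Chemoselective silyl ether formation, since the bulky chlorosilane should react with the primary allylic hydroxyl much faster than with either secondary carbinol.

Step 3
Reactants: 4 diol
Product: 5 dienol with free 6α-OH, 5α-OSiEt3 and C7-OTBDPS
Conditions: TESCl (1.05 equiv), imidazole, CH2Cl2, −40 °C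
Reagents that add atoms: chlorotriethylsilane, CC[Si](Cl)(CC)CC
Why: Kinetic regioselective monosilylation, because the C5 hydroxyl is flanked only by an sp2 CH whereas the C6 hydroxyl is shielded by C1 and its silyloxymethyl arm, as in the known distal-selective silylation of 3-substituted arene cis-dihydrodiols.

Step 4
Reactants: 5 dienol
Product: 6 1α,2α-epoxide (oxirane syn to the 6α-OH; C7 arm β; 5α-OSiEt3; C3=C4 retained)
Conditions: VO(acac)2 (5 mol %), t-BuOOH (1.3 equiv, in decane), CH2Cl2, 0 °C to rt
Reagents that add atoms: tert-butyl hydroperoxide, CC(C)(C)OO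
Why: VO(acac)2 is oxidised by t-BuOOH to a pentavalent vanadium alkoxide that binds the C6 hydroxyl as a vanadate ester and the hydroperoxide as a side-on alkylperoxide, and the activated peroxide oxygen is passed to the C1=C2 alkene inside this complex. The closest known reaction type is the vanadium-catalysed epoxidation of cyclic allylic alcohols, which gives syn epoxy alcohols, and its use on dienols, which gives vinyl epoxides. The oxirane ring is closed by concerted, suprafacial transfer of one oxygen atom to both alkene carbons, so the C1–O and C2–O bonds form in one event and a 7-oxabicyclo[4.1.0]hept-2-ene results. C1 and C2 are both set by the C6 stereocentre, because the metal tether holds the peroxide on the α face; the oxirane is therefore syn to the C6 hydroxyl and the C7 arm ends on the β face. Site selectivity between the two alkenes of the diene is needed and is secured because only C1=C2 is allylic to the free hydroxyl (the C5 oxygen is silylated and C3=C4 is only homoallylic) and it is the trisubstituted, more electron-rich alkene; face selectivity is secured by the bound hydroxyl. Low temperature and a small excess of oxidant guard against oxidation of the carbinol and against a second epoxidation.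

Step 5
Reactants: 6 vinyl epoxide; 7 benzoic acid
Product: 8 2β-benzoyloxy-1α,6α-diol (5α-OSiEt3, C7-OTBDPS, C3=C4)
Conditions: PhCO2H (1.5 equiv), Ti(OiPr)4 (1.5 equiv), CH2Cl2, 0 °C to rt
Reagents that add atoms: benzoic acid (7), OC(=O)c1ccccc1
Why: Ti(OiPr)4-mediated opening of a 2,3-epoxy alcohol by a carboxylic acid at the carbon remote from the carbinol; titanium bridges the cis C6 hydroxyl and the oxirane oxygen, and benzoate attacks C2, the allylic and less substituted terminus, anti to the C2–O bond (SN2, inversion), which gives the 2β-benzoate trans to the retained 1α-hydroxyl.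

Step 6
Reactants: 8 diol
Product: 9 1α,6α-O-isopropylidene derivative of 8 (cis-fused dioxolane)
Conditions: 2-methoxypropene (5 equiv), PPTS (5 mol %), CH2Cl2, 0 °C to rt
Reagents that add atoms: 2-methoxypropene, COC(C)=C
Why: Acid-catalysed ketalisation of the only free diol, the cis C1/C6 pair, under anhydrous, weakly acidic conditions that should leave the triethylsilyl ether in place.

Step 7
Reactants: 9 acetonide
Product: 10 5α-alcohol (2β-OBz, 1α,6α-acetonide, C7-OTBDPS)
Conditions: HF·pyridine, pyridine, THF, 0 °C
Reagents that add atoms: none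
Why: Selective fluoride-mediated desilylation, as a secondary triethylsilyl ether is cleaved by buffered HF·pyridine far faster than a tert-butyldiphenylsilyl ether while ketal and ester are inert.

Step 8
Reactants: 10 allylic alcohol; 7 benzoic acid
Product: 11 2β,5β-dibenzoate (1α,6α-acetonide, C7-OTBDPS)
Conditions: PhCO2H, PPh3, DIAD (1.5 equiv each), toluene, 0 °C to rt
Reagents that add atoms: benzoic acid (7), OC(=O)c1ccccc1
Why: Mitsunobu reaction, in which the C5 oxyphosphonium ion is displaced by benzoate from the β face, anti to the leaving group and to the neighbouring C6 oxygen, so C5 is inverted to the 5β-benzoate.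

Step 9
Reactants: 11 silyl ether
Product: 12 C7 primary alcohol (2β,5β-dibenzoate, 1α,6α-acetonide)
Conditions: HF·pyridine, THF, 0 °C to rt (plastic vessel)
Reagents that add atoms: none
Why: Fluoride-mediated Si–O cleavage under acidic rather than basic conditions, chosen so that the freed C7 hydroxyl does not take over the cis C2 benzoate by acyl migration.

Step 10
Reactants: 12 acetonide
Product: 13 (1R,4S,5S,6S)-5,6-dihydroxy-5-(hydroxymethyl)cyclohex-2-ene-1,4-diyl dibenzoate (route numbering: 1α-OH, C7H2OH β, 2β-OBz, 5β-OBz, 6α-OH), CNP0212417.1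
Conditions: TFA/H2O (9:1), 0 °C, then evaporation with toluene
Reagents that add atoms: none
Why: Acid-catalysed hydrolysis of the isopropylidene ketal, which touches no stereocentre and should be faster at 0 °C than acid-promoted benzoate migration; the volatile reagents allow a base-free work-up.

**Compound list**

1 | (1S,2S)-3-bromocyclohexa-3,5-diene-1,2-diol | BrC1=CC=C[C@H](O)[C@@H]1O | starting material
2 | (tributylstannyl)methanol | CCCC[Sn](CCCC)(CCCC)CO | starting material
3 | (1S,2R)-3-(hydroxymethyl)cyclohexa-3,5-diene-1,2-diol | OCC1=CC=C[C@H](O)[C@@H]1O | intermediate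
4 | C7 tert-butyldiphenylsilyl ether of 3 (5α,6α-diol) | CC(C)(C)[Si](c1ccccc1)(c1ccccc1)OCC1=CC=C[C@H](O)[C@@H]1O | intermediate
5 | dienol: 6α-OH, 5α-OSiEt3, C7-OTBDPS | CC(C)(C)[Si](c1ccccc1)(c1ccccc1)OCC1=CC=C[C@H](O[Si](CC)(CC)CC)[C@@H]1O | intermediate
6 | 1α,2α-vinyl epoxide syn to 6α-OH (5α-OSiEt3, C7-OTBDPS) | CC(C)(C)[Si](c1ccccc1)(c1ccccc1)OC[C@@]12O[C@@H]1C=C[C@H](O[Si](CC)(CC)CC)[C@@H]2O | intermediate
7 | benzoic acid | OC(=O)c1ccccc1 | starting material
8 | 2β-benzoate 1α,6α-diol (5α-OSiEt3, C7-OTBDPS) | O=C(O[C@H]1C=C[C@H](O[Si](CC)(CC)CC)[C@H](O)[C@@]1(O)CO[Si](c2ccccc2)(c2ccccc2)C(C)(C)C)c1ccccc1 | intermediate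
9 | 1α,6α-acetonide of 8 | O=C(O[C@H]1C=C[C@H](O[Si](CC)(CC)CC)[C@@H]2OC(C)(C)O[C@]12CO[Si](c3ccccc3)(c3ccccc3)C(C)(C)C)c1ccccc1 | intermediate
10 | 5α-alcohol (2β-OBz, 1α,6α-acetonide, C7-OTBDPS) | O=C(O[C@H]1C=C[C@H](O)[C@@H]2OC(C)(C)O[C@]12CO[Si](c3ccccc3)(c3ccccc3)C(C)(C)C)c1ccccc1 | intermediate
11 | 2β,5β-dibenzoate (1α,6α-acetonide, C7-OTBDPS) | O=C(O[C@H]1C=C[C@@H](OC(=O)c3ccccc3)[C@@H]2OC(C)(C)O[C@]12CO[Si](c4ccccc4)(c4ccccc4)C(C)(C)C)c1ccccc1 | intermediate
12 | 2β,5β-dibenzoate 1α,6α-acetonide with free C7-OH | O=C(O[C@H]1C=C[C@@H](OC(=O)c3ccccc3)[C@@H]2OC(C)(C)O[C@]12CO)c1ccccc1 | intermediate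
13 | (1R,4S,5S,6S)-5,6-dihydroxy-5-(hydroxymethyl)cyclohex-2-ene-1,4-diyl dibenzoate | O=C(O[C@H]1C=C[C@@H](OC(=O)c2ccccc2)[C@H](O)[C@@]1(O)CO)c1ccccc1 | target

**Step count and risks**

Total step count: 10. Longest linear sequence: 10 steps (from 1).

Steps most likely to fail:

Step 4 (key step). The dienol may be lost to aromatisation (loss of water or silanol under the Lewis-acidic metal) or to oxidation of the carbinol before oxygen transfer, and the vinyl oxirane may open under the same conditions. Fallback from 5, returning at 6: the oxygen is delivered through a carbonate tether instead of a metal peroxide. Compound 5 is acylated with Boc2O and DMAP (CH2Cl2, rt) to the C6 tert-butyl carbonate of the dienol F1. IBr in toluene at −80 °C then forms the iodonium ion on the β face of C1=C2, and the carbonate carbonyl oxygen closes onto C1 from the α face (five-membered ring) to give the cis-fused C6/C1 cyclic carbonate with a 2β-iodide F2. K2CO3 in MeOH at 0 °C cleaves the carbonate, and the C1 alkoxide displaces the C2 iodide from the α face, which gives 6.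

Step 1. Transfer of the hydroxymethyl group from tin may be slow at a temperature at which the unprotected diene diol dehydrates to a phenol or dimerises by Diels–Alder reaction, and the polar triol may be lost on removal of tin residues. Fallback from 1, returning at 3: the carbon is brought in as carbon monoxide. Pd(OAc)2/PPh3, CO (1 atm), MeOH and Et3N at 60 °C should give methyl (5S,6R)-5,6-dihydroxycyclohexa-1,3-diene-1-carboxylate F3, whose acceptor group slows dehydration. Reduction with i-Bu2AlH (excess, THF, −78 to 0 °C) converts the ester into the primary allylic alcohol 3.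

Step 8. Benzoate may attack at C3 with allylic transposition, or elimination toward a diene may occur, instead of direct displacement at C5. Fallback from 10, returning at 11: activation and displacement are separated. MsCl and Et3N (CH2Cl2, −20 °C) give the 5α-methanesulfonate F4, and PhCO2Cs with 18-crown-6 in toluene (rt to 50 °C) displaces it by SN2 with inversion to give 11.

**Further compounds**

F1 | step 4 | C6 tert-butyl carbonate of dienol 5 | CC(C)(C)[Si](c1ccccc1)(c1ccccc1)OCC1=CC=C[C@H](O[Si](CC)(CC)CC)[C@@H]1OC(=O)OC(C)(C)C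
F2 | step 4 | 2β-iodo C6/C1 cis-fused cyclic carbonate (5α-OSiEt3, C7-OTBDPS) | I[C@H]1C=C[C@H](O[Si](CC)(CC)CC)[C@@H]2OC(=O)O[C@]12CO[Si](c3ccccc3)(c3ccccc3)C(C)(C)C
F3 | step 1 | methyl (5S,6R)-5,6-dihydroxycyclohexa-1,3-diene-1-carboxylate | COC(=O)C1=CC=C[C@H](O)[C@@H]1O
F4 | step 8 | 5α-methanesulfonate of 10 | O=C(O[C@H]1C=C[C@H](OS(C)(=O)=O)[C@@H]2OC(C)(C)O[C@]12CO[Si](c3ccccc3)(c3ccccc3)C(C)(C)C)c1ccccc1
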